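Ring B (C9a, C9, C10, C11, C12, C1) is cut at C10–C11 and C1–C12: C11 and C12 are the γ- and β-carbons of a 3-methylbutenolide, and C10–C9–C9a(=O)–C1 is an enone with an enolisable α'-CH2. One flask therefore joins a 2-silyloxyfuran to an acyclic enone, whose far end holds C2 and C3 as an acetal-masked aldehyde, by an amine-catalysed vinylogous Michael addition followed by an enamine Michael closure; this gives the cis-fused keto-lactone with C10, C11, C12 and C13 set. Alkylation at C9 with a four-carbon amine chain, one tethered Paal–Knorr condensation (pyrrole and azepine), C3 formylation and a lactone annulation complete the target.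

Key step: step 4

Numbering remark: atom numbers are the usual Stemona ones (C9a, C3 pyrrole α-carbons; C1, C2 pyrrole β-carbons; C5–C8 azepine CH2 groups; C9 ring-fusion CH; C10 ethyl-bearing CH; C11 O-bearing CH; C12, C13 lactone CH carbons; C18–C21 pendant lactone).

Assumption: the cinchona amine (quinine- or quinidine-derived pseudoenantiomer) and the SEGPHOS enantiomer are taken to be the ones that give the 10R,11R and the 18S series; the steps are written for that choice.

Step 1
Reactants: 1 2-(2-bromoethyl)-1,3-dioxolane; 2 (E)-pent-2-enal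
Product: 4 (E)-1-(1,3-dioxolan-2-yl)hept-4-en-3-ol (racemic at the carbinol carbon), via Grignard reagent 3 (not isolated)
Conditions: Mg turnings, THF, 25–30 °C; then 2, THF, −78 to 0 °C; aq NH4Cl
Reagents that add atoms: none
Why: The acetal-bearing Grignard reagent, kept below 30 °C so that it does not fragment, adds 1,2 to the enal at low temperature (Grignard addition), and the racemic carbinol centre is removed in step 2.

Step 2
Reactants: 4 (E)-1-(1,3-dioxolan-2-yl)hept-4-en-3-ol
Product: 5 (E)-1-(1,3-dioxolan-2-yl)hept-4-en-3-one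
Conditions: activated MnO2 (excess), CH2Cl2, rt
Reagents that add atoms: none
Why: Activated MnO2 oxidises only the allylic alcohol and leaves the acetal and the E-alkene untouched (allylic alcohol oxidation).

Step 3
Reactants: 6 3-methylfuran-2(5H)-one
Product: 7 3-methyl-2-(trimethylsilyloxy)furan
Conditions: TMSOTf, Et3N, CH2Cl2, 0 °C; pentane, filtration under argon; used at once
Reagents that add atoms: trimethylsilyl trifluoromethanesulfonate, C[Si](C)(C)OS(=O)(=O)C(F)(F)F
Why: Soft enolisation of the butenolide by TMSOTf and Et3N gives the aromatic 2-silyloxyfuran, the γ-nucleophilic form of the lactone (silyl dienolate formation).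

Step 4
Reactants: 5 (E)-1-(1,3-dioxolan-2-yl)hept-4-en-3-one; 7 3-methyl-2-(trimethylsilyloxy)furan
Product: 9 cis-fused keto-lactone (3S,3aR,7R,7aR)-4-(1,3-dioxolan-2-ylmethyl)-7-ethyl-3-methyl-3a,6,7,7a-tetrahydro-1-benzofuran-2,5(3H,4H)-dione (both C4 epimers), via butenolide ketone 8 (not isolated)
Conditions: 9-amino-9-deoxy-epi-quinine (20 mol%), CF3CO2H (40 mol%), H2O (2 equiv), CHCl3, 0 °C to rt; then pyrrolidine, AcOH (1 equiv each), 40 °C
Reagents that add atoms: none
Why: Proposed new method: the primary amine salt turns enone 5 into an iminium ion that silyloxyfuran 7 attacks at C10 through its γ-carbon (C11), water taking the silyl group and hydrolysis releasing butenolide ketone 8, whose ketone then forms the C9a=C1 enamine with pyrrolidinium acetate, adds to the butenolide β-carbon C12 and leaves a lactone enolate that is protonated at C13. The closest known reactions are amine-catalysed asymmetric vinylogous Mukaiyama–Michael additions of 2-silyloxyfurans to enals and enones (with the direct addition of the free furanone as the pathway that takes over if 7 is desilylated first) and iminium–enamine Michael–Michael cascades, and what is new is their union in one flask on this pair of partners. Ring B closes in a 6-(enolendo)-exo-trig mode through a chair with the ethyl group equatorial. C10 and C11 (10R,11R, ethyl and ring oxygen anti when C9–C12 is drawn zigzag) are set by the chiral amine, which shields one face of the iminium ion; C12 is set by the tether through C10–C11, which lets C1 reach only the butenolide face that gives the cis ring fusion; C13 is set by protonation on the convex face of the bicyclic enolate (H-11, H-12 and H-13 all cis); C1 is left uncontrolled because it becomes a pyrrole carbon. The step needs the enamine on the C1 side and the anti adduct: the first is secured because closure from C9 would make a four-membered ring while enamine formation is reversible, the second rests on the catalyst and is the point to verify on the first run.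

Step 5
Reactants: 10 (E)-1,4-dibromobut-2-ene; 11 di-tert-butyl iminodicarboxylate
Product: 12 di-tert-butyl N-[(E)-4-bromobut-2-enyl]imidodicarbonate
Conditions: K2CO3, DMF, rt; 10 in threefold excess (recovered)
Reagents that add atoms: none
Why: The imide N–H is acidic enough for carbonate, the allylic bromide is a fast SN2 partner and the excess of dibromide suppresses double substitution (imide N-alkylation, Gabriel type).

Step 6
Reactants: 9 cis-fused keto-lactone; 12 di-tert-butyl N-[(E)-4-bromobut-2-enyl]imidodicarbonate
Product: 14 di-tert-butyl N-[(E)-4-[(3S,3aR,6R,7R,7aR)-4-(1,3-dioxolan-2-ylmethyl)-7-ethyl-3-methyl-2,5-dioxooctahydro-1-benzofuran-6-yl]but-2-enyl]imidodicarbonate, via lithium enolate 13 (not isolated)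
Conditions: LiN(iPr)2 (1.05 equiv), THF, −78 °C; then 12, DMPU, −78 to −30 °C; crude product, DBU (0.2 equiv), CH2Cl2, rt
Reagents that add atoms: none
Why: LiN(iPr)2 at −78 °C removes a proton from the less substituted α-carbon C9 faster than the tertiary C1–H or the lactone C13–H, the allylic bromide alkylates C9 on the face away from the axial C11–O bond (kinetic enolate alkylation), and DBU equilibrates C9 so that the chain is equatorial and trans to ethyl (9R).

Step 7
Reactants: 14 alkylated ketone with the but-2-enyl chain
Product: 15 di-tert-butyl N-[4-[(3S,3aR,6R,7R,7aR)-4-(1,3-dioxolan-2-ylmethyl)-7-ethyl-3-methyl-2,5-dioxooctahydro-1-benzofuran-6-yl]butyl]imidodicarbonate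
Conditions: H2 (1 atm), Pd/C (5%), EtOAc, rt
Reagents that add atoms: none
Why: Palladium on carbon saturates the disubstituted alkene under one atmosphere of hydrogen, conditions under which ketone, lactone, acetal and carbamates are inert (catalytic hydrogenation), and no stereocentre is created.

Step 8
Reactants: 15 ketone with the protected 4-aminobutyl chain on C9
Product: 17 tetracyclic pyrrole (9R,10R,11R,12S,13S; the target skeleton with C3–H in place of the pendant lactone), via amino keto aldehyde 16 (not isolated)
Conditions: CF3CO2H/H2O (9:1), CH2Cl2, 0 °C to rt; evaporate; NaOAc, AcOH, EtOH (0.005 M), 60 °C, argon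
Reagents that add atoms: none
Why: Aqueous acid removes both Boc groups and the dioxolane, and in buffered dilute solution the primary amine condenses with the C9a ketone (seven-membered imine or enamine, which closes the azepine) and then with the C3 aldehyde, loss of two molecules of water giving the aromatic pyrrole (Paal–Knorr synthesis), in which C1 is sp2 and C9, epimerisable only before aromatisation, is expected to keep the equatorial 9R arrangement.

Step 9
Reactants: 17 tetracyclic pyrrole
Product: 19 C3 carbaldehyde of 17, via iminium chloride 18 (not isolated)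
Conditions: POCl3, DMF, ClCH2CH2Cl, 0 °C to rt; then aq NaOAc, rt
Reagents that add atoms: N,N-dimethylformamide, CN(C)C=O (formyl carbon); water, O (formyl oxygen)
Why: The chloroiminium ion attacks the only unsubstituted α-position of the electron-rich pyrrole (C3) and hydrolysis releases the aldehyde, which also stabilises the pyrrole against air (Vilsmeier–Haack formylation).

Step 10
Reactants: 19 pyrrole C3 carbaldehyde; 20 ethyl 2-(acetoxymethyl)acrylate
Product: 22 (18S)-α-methylene-γ-butyrolactone on C3 (9R,10R,11R,12S,13S,18S), via hydroxy ester 21 (not isolated)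
Conditions: [Ir(cod)Cl]2 (2.5 mol%), SEGPHOS (5 mol%, enantiomer as assumed above), 4-cyano-3-nitrobenzoic acid (10 mol%), Cs2CO3 (20 mol%), iPrOH (2 equiv), THF, 70 °C; then DBU (cat.), rt, if ring closure is incomplete
Reagents that add atoms: none
Why: Transfer hydrogenation from isopropanol converts the allylic acetate into a nucleophilic 2-(ethoxycarbonyl)allyl iridium complex that adds to the aldehyde through a closed six-membered transition state in the pocket of the cyclometallated SEGPHOS benzoate catalyst, which sets C18 (S) under catalyst control, and the alkoxide closes onto the ester under base, which avoids acid ionisation of the pyrrolyl carbinol (iridium-catalysed 2-(alkoxycarbonyl)allylation with lactonisation).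

Step 11
Reactants: 22 (18S)-α-methylene-γ-butyrolactone
Product: 23 bisdehydroneotuberostemonine (9R,10R,11R,12S,13S,18S,20S)
Conditions: H2 (1 atm), RhCl(PPh3)3 (10 mol%), toluene/EtOH (1:1), rt
Reagents that add atoms: none
Why: Hydrogen is delivered to the exocyclic alkene on the lactone face opposite the pyrrolyl group at C18, so that the new methyl group is cis to it (20S), and the homogeneous rhodium catalyst does not hydrogenolyse the pyrrolyl C–O bond (homogeneous hydrogenation under steric control).

Compound list
1 | 2-(2-bromoethyl)-1,3-dioxolane | BrCCC1OCCO1 | starting material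
2 | (E)-pent-2-enal | CC/C=C/C=O | starting material
3 | [2-(1,3-dioxolan-2-yl)ethyl]magnesium bromide (formed in the flask) | Br[Mg]CCC1OCCO1 | intermediate
4 | (E)-1-(1,3-dioxolan-2-yl)hept-4-en-3-ol, racemic | CC/C=C/C(O)CCC1OCCO1 | intermediate
5 | (E)-1-(1,3-dioxolan-2-yl)hept-4-en-3-one | CC/C=C/C(=O)CCC1OCCO1 | intermediate
6 | 3-methylfuran-2(5H)-one | CC1=CCOC1=O | starting material
7 | 3-methyl-2-(trimethylsilyloxy)furan | Cc1ccoc1O[Si](C)(C)C | intermediate
8 | (5R)-5-[(3R)-7-(1,3-dioxolan-2-yl)-5-oxoheptan-3-yl]-3-methylfuran-2(5H)-one (formed in the flask) | CC[C@H](CC(=O)CCC1OCCO1)[C@H]1OC(=O)C(C)=C1 | intermediate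
9 | (3S,3aR,7R,7aR)-4-(1,3-dioxolan-2-ylmethyl)-7-ethyl-3-methyl-3a,6,7,7a-tetrahydro-1-benzofuran-2,5(3H,4H)-dione, cis-fused, both C4 (Stemona C1) epimers | CC[C@H]1[C@H]2OC(=O)[C@@H](C)[C@H]2C(CC3OCCO3)C(=O)C1 | intermediate
10 | (E)-1,4-dibromobut-2-ene | BrC/C=C/CBr | starting material
11 | di-tert-butyl iminodicarboxylate | CC(C)(C)OC(=O)NC(=O)OC(C)(C)C | starting material
12 | di-tert-butyl N-[(E)-4-bromobut-2-enyl]imidodicarbonate | BrC/C=C/CN(C(=O)OC(C)(C)C)C(=O)OC(C)(C)C | intermediate
13 | lithium enolate of 9 toward C6 (Stemona C9) (formed in the flask) | CC[C@H]1[C@H]2OC(=O)[C@@H](C)[C@H]2C(CC3OCCO3)C(O[Li])=C1 | intermediate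
14 | di-tert-butyl N-[(E)-4-[(3S,3aR,6R,7R,7aR)-4-(1,3-dioxolan-2-ylmethyl)-7-ethyl-3-methyl-2,5-dioxooctahydro-1-benzofuran-6-yl]but-2-enyl]imidodicarbonate | CC[C@H]1[C@H]2OC(=O)[C@@H](C)[C@H]2C(CC3OCCO3)C(=O)[C@@H]1C/C=C/CN(C(=O)OC(C)(C)C)C(=O)OC(C)(C)C | intermediate
15 | di-tert-butyl N-[4-[(3S,3aR,6R,7R,7aR)-4-(1,3-dioxolan-2-ylmethyl)-7-ethyl-3-methyl-2,5-dioxooctahydro-1-benzofuran-6-yl]butyl]imidodicarbonate | CC[C@H]1[C@H]2OC(=O)[C@@H](C)[C@H]2C(CC3OCCO3)C(=O)[C@@H]1CCCCN(C(=O)OC(C)(C)C)C(=O)OC(C)(C)C | intermediate
16 | [(3S,3aR,6R,7R,7aR)-6-(4-aminobutyl)-7-ethyl-3-methyl-2,5-dioxooctahydro-1-benzofuran-4-yl]acetaldehyde, as its ammonium trifluoroacetate (formed in the flask) | CC[C@H]1[C@H]2OC(=O)[C@@H](C)[C@H]2C(CC=O)C(=O)[C@@H]1CCCC[NH3+].[O-]C(=O)C(F)(F)F | intermediate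
17 | tetracyclic pyrrole (9R,10R,11R,12S,13S), C3 unsubstituted: cis-fused α-methyl lactone on ring B, ring B fused to the pyrrole at C1–C9a, azepine closed from N through C5–C8 to C9 | CC[C@H]1[C@H]2OC(=O)[C@@H](C)[C@H]2c2ccn3c2[C@@H]1CCCC3 | intermediate
18 | C3 (dimethyliminio)methyl derivative of 17, chloride (formed in the flask) | CC[C@H]1[C@H]2OC(=O)[C@@H](C)[C@H]2c2cc(C=[N+](C)C)n3c2[C@@H]1CCCC3.[Cl-] | intermediate
19 | C3 carbaldehyde of 17 | CC[C@H]1[C@H]2OC(=O)[C@@H](C)[C@H]2c2cc(C=O)n3c2[C@@H]1CCCC3 | intermediate
20 | ethyl 2-(acetoxymethyl)acrylate | C=C(COC(C)=O)C(=O)OCC | starting material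
21 | ethyl 2-[(2S)-2-hydroxy-2-(C3 pyrrolyl)ethyl]acrylate, the 18S carbinol (formed in the flask) | CC[C@H]1[C@H]2OC(=O)[C@@H](C)[C@H]2c2cc([C@@H](O)CC(=C)C(=O)OCC)n3c2[C@@H]1CCCC3 | intermediate
22 | (18S)-α-methylene-γ-butyrolactone on C3 | CC[C@H]1[C@H]2OC(=O)[C@@H](C)[C@H]2c2cc([C@@H]3CC(=C)C(=O)O3)n3c2[C@@H]1CCCC3 | intermediate
23 | bisdehydroneotuberostemonine (9R,10R,11R,12S,13S,18S,20S) | CC[C@H]1[C@H]2OC(=O)[C@@H](C)[C@H]2c2cc([C@@H]3C[C@H](C)C(=O)O3)n3c2[C@@H]1CCCC3 | target

Total step count: 11. Longest linear sequence: 9 steps (steps 1, 2, 4, 6, 7, 8, 9, 10, 11).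

Steps most likely to fail

Step 4. The intermolecular addition may give the wrong relative sense at C10–C11 or too little facial selectivity, the silyloxyfuran may be protonated before it adds, or the enamine closure may stall at 8. Fallback, from 7 back to 9: the C10–C11 bond is made on a chelating acceptor by the known anti-selective copper bis(oxazoline) Mukaiyama–Michael addition. (E)-Pent-2-enoic acid is converted (pivaloyl chloride, Et3N; then oxazolidin-2-one, LiCl) into 3-[(E)-pent-2-enoyl]-1,3-oxazolidin-2-one F1. Compound 7 adds to F1 under Cu(OTf)2 and the tBu-box enantiomer that gives the 10R,11R series (CH2Cl2, −25 °C) to form 3-[(3R)-3-[(2R)-4-methyl-5-oxo-2,5-dihydrofuran-2-yl]pentanoyl]-1,3-oxazolidin-2-one F2. LiSEt in THF at 0 °C exchanges the oxazolidinone for the thioester S-ethyl (3R)-3-[(2R)-4-methyl-5-oxo-2,5-dihydrofuran-2-yl]pentanethioate F3. Fukuyama coupling of F3 with [2-(1,3-dioxolan-2-yl)ethyl]zinc bromide F4 (from 1, Zn dust, LiCl, THF) under PdCl2(PPh3)2 gives 8, which is then isolated and closed to 9 with pyrrolidine and AcOH in a separate operation.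

Step 8. Intermolecular imine formation and oligomerisation may outrun the seven-membered closure, and the free 1,4-keto aldehyde may cyclise to a furan or undergo aldol condensation under acid. Fallback, from 9 back to 17: the azepine is closed by N-alkylation instead of condensation. Enolate 13 is alkylated with 1-chloro-4-iodobutane (DMPU, −78 to −20 °C) to the C9 4-chlorobutyl ketone F5. Aqueous CF3CO2H frees the chloro keto aldehyde F6, which is not isolated but treated with NH4OAc in AcOH/EtOH to give, by an ordinary intermolecular Paal–Knorr reaction with ammonia, the N–H pyrrole F7. NaH with catalytic NaI in DMF at 0 °C then closes the seven-membered ring by intramolecular N-alkylation and delivers 17.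

Step 10. Carbonyl addition may be sluggish because the formyl group is deactivated as a vinylogous formamide, so that simple transfer hydrogenation of the aldehyde competes, and facial selectivity may erode on this hindered heteroaryl aldehyde. Fallback, from 19 back to 22: zinc-mediated Barbier allylation with ethyl 2-(bromomethyl)acrylate (Zn dust, THF, aq NH4Cl; Dreiding–Schmidt lactone synthesis). This stoichiometric allylzinc addition does not depend on the iridium cycle, but it is not expected to control C18. It should give hydroxy ester 21 together with its C18 epimer F8, which close (DBU if needed) to 22 and the 18R lactone F9. The two diastereomeric lactones are separated by chromatography and 22 goes on to step 11.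

Further compounds
F1 | step 4 | 3-[(E)-pent-2-enoyl]-1,3-oxazolidin-2-one | CC/C=C/C(=O)N1CCOC1=O
F2 | step 4 | 3-[(3R)-3-[(2R)-4-methyl-5-oxo-2,5-dihydrofuran-2-yl]pentanoyl]-1,3-oxazolidin-2-one | CC[C@H](CC(=O)N1CCOC1=O)[C@H]1OC(=O)C(C)=C1
F3 | step 4 | S-ethyl (3R)-3-[(2R)-4-methyl-5-oxo-2,5-dihydrofuran-2-yl]pentanethioate | CC[C@H](CC(=O)SCC)[C@H]1OC(=O)C(C)=C1
F4 | step 4 | [2-(1,3-dioxolan-2-yl)ethyl]zinc bromide | Br[Zn]CCC1OCCO1
F5 | step 8 | (3S,3aR,6R,7R,7aR)-6-(4-chlorobutyl)-4-(1,3-dioxolan-2-ylmethyl)-7-ethyl-3-methyl-3a,6,7,7a-tetrahydro-1-benzofuran-2,5(3H,4H)-dione | CC[C@H]1[C@H]2OC(=O)[C@@H](C)[C@H]2C(CC3OCCO3)C(=O)[C@@H]1CCCCCl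
F6 | step 8 | [(3S,3aR,6R,7R,7aR)-6-(4-chlorobutyl)-7-ethyl-3-methyl-2,5-dioxooctahydro-1-benzofuran-4-yl]acetaldehyde | CC[C@H]1[C@H]2OC(=O)[C@@H](C)[C@H]2C(CC=O)C(=O)[C@@H]1CCCCCl
F7 | step 8 | N–H pyrrole (9R,10R,11R,12S,13S) fused to ring B and the lactone, with a 4-chlorobutyl chain on C9 | CC[C@H]1[C@H]2OC(=O)[C@@H](C)[C@H]2c2cc[nH]c2[C@@H]1CCCCCl
F8 | step 10 | C18 epimer (18R) of hydroxy ester 21 | CC[C@H]1[C@H]2OC(=O)[C@@H](C)[C@H]2c2cc([C@H](O)CC(=C)C(=O)OCC)n3c2[C@@H]1CCCC3
F9 | step 10 | C18 epimer (18R) of α-methylene lactone 22 | CC[C@H]1[C@H]2OC(=O)[C@@H](C)[C@H]2c2cc([C@H]3CC(=C)C(=O)O3)n3c2[C@@H]1CCCC3
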